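Autumn levels off at 8% of the starting material charged, below the 27.7% its coupling partner allows, so I ask what share of the coupling partner becomes target.

common to all: starting material 0.65 M

| flask | coupling partner | free catalyst | remark | time |
|---|---|---|---|---|
| autumn | 0.18 M | 32 mM | run made earlier |  |
| dusk | 0.86 M | 32 mM | run made earlier |  |
| midnight | 0.65 M | 55 mM | run made earlier |  |
| epsilon | 0.650 M | 32 mM |  | 30 min |
| delta | 0.150 M | 120 mM |  | 30 min |

- autumn (time / min: target / %, starting material / %): 1.33: 4, 91; 2.50: 5, 94; 4.00: 5, 89; 8.00: 8, 87; 15.0: 8, 86
- dusk (time / min: target / %, starting material / %): 1.33: 3, 89; 4.00: 14, 80; 8.00: 26, 71; 10.0: 29, 65; 15.0: 31, 65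
- midnight (time / min: target / %, starting material / %): 3.00: 18, 74; 6.00: 29, 64; 10.0: 33, 58; 12.0: 36, 54; 15.0: 36, 55

(standard deviation of a reading: 1.5 percentage points)



- which of the two ends with the higher amount of target, in percent of the starting material charged ("neither" if they lie within 2 percentage points) (epsilon / delta / neither)
- target at the end, in percent of the starting material charged, epsilon
- target at the end, in percent of the starting material charged, delta

Does the plateau follow the coupling partner? I call the catch, f, the target at the plateau per coupling partner charged: 28.9% in autumn and 23.4% in dusk, at equal catalyst, with a 4.78-fold change of charge. It roughly does.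

Does the catch follow the free catalyst? Midnight, with more free catalyst, reads a catch of 36.0%. I therefore take w, the odds f/(1−f) per unit of catalyst charged, as the carried number: midnight gives 10.2 M⁻¹, which lies between dusk and autumn.

Which flask wins? Midnight reads the same at 12.0 min and 15.0 min, so I treat 30 min as plateau. My w gives epsilon a catch of 24.7%, hence 24.7% of the starting material charged. It gives delta a catch of 55.1%, hence 12.7% of the starting material charged, so I expect epsilon to end higher.

The forecast, holding that “the catalyst is dying”, says epsilon, with 25% against 15.5%.

The flask gives 26.6% for epsilon and 14.7% for delta, so epsilon ends higher.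

    starting material + free catalyst ⇌ catalyst intermediate A (K = 3.60 M⁻¹, k = 340 M⁻¹ min⁻¹)
    catalyst intermediate A ⇌ catalyst intermediate B (K = 24.0, k = 2.70 min⁻¹)
    coupling partner + catalyst intermediate B ⇌ catalyst intermediate C (K = 0.560 M⁻¹, k = 280 M⁻¹ min⁻¹)
    catalyst intermediate C → free catalyst + target (k = 8.00 min⁻¹)
    coupling partner → decomposed reagent (k = 0.190 min⁻¹)

In epsilon the coupling partner, the limiting reagent, falls to 0.012% of its charge, with 0.477 M as decomposed reagent against 0.173 M as target. In delta those amounts are 0.0546 M and 0.0954 M, a catch of 63.6%, above my 55.1%. For the neighbour flask, delta with 0.060 M of coupling partner, w gives 5.09% and delta's own catch gives 5.87%; that flask ends at 6.03%.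

All runs come from a simulation for substances that don't exist; the scatter is artificial.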